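## Retrosynthetic overview

1. The aryl–C(=O) bond is made last: Negishi acylation of a diortho-MOM-protected arylzinc with the acid chloride of the fully substituted cyclohexene carboxylic acid, then MOM removal.
2. Key step: the cyclohexene is made not by a Diels–Alder reaction but by an Ireland–Claisen ring contraction of a cis-4-phenyl-6-alkenyl δ-lactone. One [3,3] shift forms C1–C2, creates the C3=C4 alkene, and sets C1 and C2 by chirality transfer with no regiochemical ambiguity.
3. The lactone comes from CBS reduction and lactonisation of an enone. The enone is assembled by Negishi acylation from the (R)-monomethyl ester of 3-phenylglutaric acid (desymmetrised anhydride, sets the phenyl-bearing centre) and an (E)-alkenyl iodide (prenyl bromide + propynyl Grignard reagent, then hydrozirconation–iodination).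
4. Ring order: the δ-lactone (temporary heterocycle) first, then the carbocycle by ring contraction; the aromatic ring is bought in, adjusted by Dakin oxidation and attached last.

Ring numbering used below: C1 bears the C=O, C2 the prenyl group, C3 the methyl group, C6 the phenyl group; the target is (1R,2S,6R).

Assumption: (DHQ)2AQN is taken to give the (R)-hemiester in the anhydride methanolysis; should the optical rotation show the opposite sense, the pseudoenantiomeric (DHQD)2AQN is used and nothing else changes.

## Route

**Step 1**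
Reactants: 1 1-bromo-3-methylbut-2-ene (prenyl bromide); 2 prop-1-yn-1-ylmagnesium bromide
Product: 3 6-methylhept-5-en-2-yne
Conditions: CuI (5 mol %), THF, 0 °C → rt
Reagents that add atoms: none
Why: Copper-catalysed allylic alkynylation (SN2 cross-coupling of an alkynyl Grignard reagent): the alkynylcopper formed in situ displaces bromide at the unhindered primary carbon of the prenyl unit and gives the skipped enyne with no stereocentre involved.

**Step 2**
Reactants: 3 6-methylhept-5-en-2-yne
Product: 5 (2E)-2-iodo-6-methylhepta-2,5-diene, via alkenylzirconocene chloride 4 (not isolated)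
Conditions: Cp2Zr(H)Cl (1.6 equiv), THF, rt → 45 °C; then I2, 0 °C
Reagents that add atoms: iodine, II
Why: Hydrozirconation–iodinolysis: Zr–H adds syn across the alkyne and, under equilibrating conditions with excess reagent, zirconium settles on C2 next to the small methyl group, so that iodine replaces zirconium with retention and the methyl group ends cis to the prenyl CH2, i.e. the (E)-iodide.

**Step 3**
Reactants: 6 3-phenylglutaric anhydride
Product: 7 (3R)-5-methoxy-5-oxo-3-phenylpentanoic acid
Conditions: MeOH (10 equiv), (DHQ)2AQN (30 mol %), Et2O, −40 °C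
Reagents that add atoms: methanol, CO
Why: Enantioselective desymmetrisation of a prochiral cyclic anhydride (cinchona-amine general-base catalysed alcoholysis): the catalyst directs methanol to one of the two enantiotopic carbonyl groups and thereby sets the phenyl-bearing stereocentre, the future ring C6, as R.

**Step 4**
Reactants: 7 (3R)-5-methoxy-5-oxo-3-phenylpentanoic acid; 5 (2E)-2-iodo-6-methylhepta-2,5-diene
Product: 11 methyl (3R,6E)-6,10-dimethyl-5-oxo-3-phenylundeca-6,9-dienoate, via acid chloride 8 (not isolated), via alkenyllithium 9 (not isolated), via alkenylzinc chloride 10 (not isolated)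
Conditions: on 7: (COCl)2, cat. DMF, CH2Cl2, 0 °C → rt, evaporate; on 5: t-BuLi (2 equiv), Et2O, −78 °C, then ZnCl2, THF, −78 → 0 °C; combine, Pd(PPh3)4 (5 mol %), THF, 0 °C → rt
Reagents that add atoms: none
Why: Negishi acylation: iodine–lithium exchange and lithium–zinc transmetalation both retain the alkene geometry, and zerovalent palladium couples the alkenylzinc with the acid chloride far faster than either reacts with the methyl ester, so the enone forms with the C3 stereocentre untouched.

**Step 5**
Reactants: 11 methyl (3R,6E)-6,10-dimethyl-5-oxo-3-phenylundeca-6,9-dienoate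
Product: 13 (4R,6R)-6-[(2E)-6-methylhepta-2,5-dien-2-yl]-4-phenyltetrahydro-2H-pyran-2-one, via hydroxy ester 12 (not isolated)
Conditions: (S)-2-methyl-CBS-oxazaborolidine (20 mol %), catecholborane (1.5 equiv), toluene, −78 °C; aq. NaOH work-up; then PPTS (10 mol %), toluene, 60 °C
Reagents that add atoms: none
Why: Corey–Bakshi–Shibata reduction then acid-catalysed lactonisation: with the α-methylalkenyl group acting as the large substituent the (S)-oxazaborolidine delivers hydride to the same carbonyl face as in acetophenone → (R)-1-phenylethanol, setting C5 as R under reagent control, and ring closure gives the cis-4,6-disubstituted lactone, from which the trans-lactone arising from any minor stereoisomer is removed by chromatography.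

**Step 6**
Reactants: 13 (4R,6R)-6-[(2E)-6-methylhepta-2,5-dien-2-yl]-4-phenyltetrahydro-2H-pyran-2-one
Product: 16 (1R,2S,6R)-3-methyl-2-(3-methylbut-2-en-1-yl)-6-phenylcyclohex-3-ene-1-carboxylic acid, via silyl ketene acetal 14 (not isolated), via silyl ester 15 (not isolated)
Conditions: LiN(i-Pr)2 (1.2 equiv), TBSCl (present from the start), DMPU, THF, −78 °C → rt; toluene, 110 °C, 4–6 h; then 1 M HCl, THF, rt
Reagents that add atoms: none
Why: Ireland–Claisen rearrangement run as a lactone ring contraction: the cyclic silyl ketene acetal must react through a boat-like [3,3] transition state in which the lactone α-carbon bonds to the alkene terminus on the face that carries the alkenyl group while the allylic C–O bond breaks, so the carbinol chirality is transferred to C1 and C2, the (E)-alkene places the prenyl group cis to the carboxyl group, and the phenyl group that was cis to the alkenyl group ends trans to the carboxyl group, giving (1R,2S,6R) and the C3=C4 alkene in one operation.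

**Step 7**
Reactants: 17 3-hydroxy-4,5-dimethoxybenzaldehyde
Product: 19 4,5-dimethoxybenzene-1,3-diol, via aryl formate 18 (not isolated)
Conditions: 30% H2O2, cat. H2SO4, MeOH, rt
Reagents that add atoms: hydrogen peroxide, OO
Why: Dakin oxidation: the electron-rich aryl group migrates to oxygen in the acid-activated peroxide adduct of the aldehyde (Baeyer–Villiger-type shift), and the resulting formate is methanolysed in the same pot to the phenol.

**Step 8**
Reactants: 19 4,5-dimethoxybenzene-1,3-diol
Product: 20 1,2-dimethoxy-3,5-bis(methoxymethoxy)benzene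
Conditions: MOMCl (2.5 equiv), i-Pr2NEt (3 equiv), CH2Cl2, 0 °C → rt
Reagents that add atoms: chloromethyl methyl ether, COCCl
Why: Williamson-type O-alkylation of both phenols by the highly reactive α-chloro ether with a hindered amine base, installing MOM groups that direct the coming lithiation and are removable under mild acid.

**Step 9**
Reactants: 16 (1R,2S,6R)-3-methyl-2-(3-methylbut-2-en-1-yl)-6-phenylcyclohex-3-ene-1-carboxylic acid; 20 1,2-dimethoxy-3,5-bis(methoxymethoxy)benzene
Product: 24 [2,6-bis(methoxymethoxy)-3,4-dimethoxyphenyl][(1R,2S,6R)-3-methyl-2-(3-methylbut-2-en-1-yl)-6-phenylcyclohex-3-en-1-yl]methanone, via acid chloride 21 (not isolated), via aryllithium 22 (not isolated), via arylzinc chloride 23 (not isolated)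
Conditions: on 16: (COCl)2, cat. DMF, CH2Cl2, 0 °C → rt, evaporate; on 20: n-BuLi (1.05 equiv), THF, 0 °C, then ZnCl2, 0 °C → rt; combine, Pd(PPh3)4 (5 mol %), THF, rt → 45 °C
Reagents that add atoms: none
Why: Directed ortho-metalation followed by Negishi acylation: butyllithium removes the ring proton flanked by the two OMOM groups (cooperative directing effect), and after transmetalation the non-basic arylzinc is acylated under zerovalent palladium catalysis without epimerising the α-stereocentre of the acid chloride, the product being too hindered to react further.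

**Step 10**
Reactants: 24 [2,6-bis(methoxymethoxy)-3,4-dimethoxyphenyl][(1R,2S,6R)-3-methyl-2-(3-methylbut-2-en-1-yl)-6-phenylcyclohex-3-en-1-yl]methanone
Product: 25 (2,6-dihydroxy-3,4-dimethoxyphenyl)[(1R,2S,6R)-3-methyl-2-(3-methylbut-2-en-1-yl)-6-phenylcyclohex-3-en-1-yl]methanone
Conditions: 3 M aq. HCl, MeOH, 40 °C
Reagents that add atoms: none
Why: Acid-catalysed acetal cleavage (MOM deprotection by transacetalisation to methanol): the aryl MOM ethers ionise readily, assisted by the ortho carbonyl group, under acidity too mild to hydrate or isomerise the two trisubstituted alkenes or to enolise the hindered ketone, so all three stereocentres are retained.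

## Compound list

1 | 1-bromo-3-methylbut-2-ene (prenyl bromide) | CC(C)=CCBr | starting material
2 | prop-1-yn-1-ylmagnesium bromide | CC#C[Mg]Br | starting material
3 | 6-methylhept-5-en-2-yne | CC#CCC=C(C)C | intermediate
4 | chlorobis(cyclopentadienyl)[(2E)-6-methylhepta-2,5-dien-2-yl]zirconium (Zr trans to C4) | C/C(=C\CC=C(C)C)[Zr](Cl)(C1C=CC=C1)C1C=CC=C1 | intermediate
5 | (2E)-2-iodo-6-methylhepta-2,5-diene | C/C(I)=C\CC=C(C)C | intermediate
6 | 3-phenylglutaric anhydride (4-phenyldihydro-2H-pyran-2,6(3H)-dione) | O=C1CC(c2ccccc2)CC(=O)O1 | starting material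
7 | (3R)-5-methoxy-5-oxo-3-phenylpentanoic acid | COC(=O)C[C@H](c1ccccc1)CC(=O)O | intermediate
8 | methyl (3S)-5-chloro-5-oxo-3-phenylpentanoate (same spatial arrangement as 7; descriptor changes by priority only) | COC(=O)C[C@H](c1ccccc1)CC(=O)Cl | intermediate
9 | [(2Z)-6-methylhepta-2,5-dien-2-yl]lithium (Li trans to C4, geometry of 5 retained; Z by priority only) | [Li]/C(C)=C/CC=C(C)C | intermediate
10 | chloro[(2E)-6-methylhepta-2,5-dien-2-yl]zinc | Cl[Zn]/C(C)=C/CC=C(C)C | intermediate
11 | methyl (3R,6E)-6,10-dimethyl-5-oxo-3-phenylundeca-6,9-dienoate | COC(=O)C[C@H](c1ccccc1)CC(=O)/C(C)=C/CC=C(C)C | intermediate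
12 | methyl (3R,5R,6E)-5-hydroxy-6,10-dimethyl-3-phenylundeca-6,9-dienoate | COC(=O)C[C@H](c1ccccc1)C[C@@H](O)/C(C)=C/CC=C(C)C | intermediate
13 | (4R,6R)-6-[(2E)-6-methylhepta-2,5-dien-2-yl]-4-phenyltetrahydro-2H-pyran-2-one (cis) | O=C1C[C@H](c2ccccc2)C[C@H](/C(C)=C/CC=C(C)C)O1 | intermediate
14 | tert-butyl(dimethyl)({(2R,4R)-2-[(2E)-6-methylhepta-2,5-dien-2-yl]-4-phenyl-3,4-dihydro-2H-pyran-6-yl}oxy)silane | CC(C)(C)[Si](C)(C)OC1=C[C@H](c2ccccc2)C[C@H](/C(C)=C/CC=C(C)C)O1 | intermediate
15 | tert-butyldimethylsilyl (1R,2S,6R)-3-methyl-2-(3-methylbut-2-en-1-yl)-6-phenylcyclohex-3-ene-1-carboxylate | CC(C)(C)[Si](C)(C)OC(=O)[C@@H]1[C@H](CC=C(C)C)C(C)=CC[C@H]1c1ccccc1 | intermediate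
16 | (1R,2S,6R)-3-methyl-2-(3-methylbut-2-en-1-yl)-6-phenylcyclohex-3-ene-1-carboxylic acid (CO2H cis to prenyl, trans to phenyl) | OC(=O)[C@@H]1[C@H](CC=C(C)C)C(C)=CC[C@H]1c1ccccc1 | intermediate
17 | 3-hydroxy-4,5-dimethoxybenzaldehyde | COc1cc(C=O)cc(O)c1OC | starting material
18 | 3-hydroxy-4,5-dimethoxyphenyl formate | COc1cc(OC=O)cc(O)c1OC | intermediate
19 | 4,5-dimethoxybenzene-1,3-diol | COc1cc(O)cc(O)c1OC | intermediate
20 | 1,2-dimethoxy-3,5-bis(methoxymethoxy)benzene | COCOc1cc(OC)c(OC)c(OCOC)c1 | intermediate
21 | (1R,2S,6R)-3-methyl-2-(3-methylbut-2-en-1-yl)-6-phenylcyclohex-3-ene-1-carbonyl chloride | ClC(=O)[C@@H]1[C@H](CC=C(C)C)C(C)=CC[C@H]1c1ccccc1 | intermediate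
22 | [2,6-bis(methoxymethoxy)-3,4-dimethoxyphenyl]lithium | COCOc1cc(OC)c(OC)c(OCOC)c1[Li] | intermediate
23 | chloro[2,6-bis(methoxymethoxy)-3,4-dimethoxyphenyl]zinc | COCOc1cc(OC)c(OC)c(OCOC)c1[Zn]Cl | intermediate
24 | [2,6-bis(methoxymethoxy)-3,4-dimethoxyphenyl][(1R,2S,6R)-3-methyl-2-(3-methylbut-2-en-1-yl)-6-phenylcyclohex-3-en-1-yl]methanone | COCOc1cc(OC)c(OC)c(OCOC)c1C(=O)[C@@H]1[C@H](CC=C(C)C)C(C)=CC[C@H]1c1ccccc1 | intermediate
25 | (2,6-dihydroxy-3,4-dimethoxyphenyl)[(1R,2S,6R)-3-methyl-2-(3-methylbut-2-en-1-yl)-6-phenylcyclohex-3-en-1-yl]methanone | COc1cc(O)c(C(=O)[C@@H]2[C@H](CC=C(C)C)C(C)=CC[C@H]2c2ccccc2)c(O)c1OC | target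

## Step count and risks

Total steps: 10. Longest linear sequence: 7 steps (1 → 2 → 4 → 5 → 6 → 9 → 10).

The three steps most likely to fail:

**Step 6, Ireland–Claisen ring contraction.** The enforced boat transition state carries a 2-methyl-substituted allyl unit and a ring phenyl group, so the rearrangement may be slow relative to decomposition or C-silylation of the lactone enolate. The fallback sets out from lactone 13 and moves the rearrangement to an aryl enol ether, so that no silyl ketene acetal and no acid chloride are needed.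
- KN(SiMe3)2 and (PhO)2P(O)Cl (THF/DMPU, −78 °C) convert 13 into the ketene acetal diphenyl phosphate F1.
- Negishi coupling of F1 with arylzinc chloride 23 (Pd(PPh3)4, THF, rt → 50 °C) gives the 6-aryl-2-alkenyl-3,4-dihydro-2H-pyran F2.
- Heating F2 (o-xylene, sealed tube, about 170 °C, BHT) brings about the Claisen ring contraction of this 2-alkenyl dihydropyran with the same boat topology and the same stereochemical outcome.
- This delivers the aryl ketone directly and comes back to the route at 24. The point to watch is retro-hetero-Diels–Alder cleavage at this temperature, which would erode the optical purity.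

**Step 9, Negishi acylation.** A diortho-substituted arylzinc must couple with an α-branched, doubly flanked acid chloride. Transmetalation may be slow enough for decarbonylation of the acylpalladium species to compete. The fallback sets out from acid 16 and replaces acyl substitution by addition to an aldehyde followed by oxidation.
- LiAlH4 (THF, 0 °C) reduces 16 to the primary alcohol F3.
- Dess–Martin periodinane (CH2Cl2, NaHCO3) gives the aldehyde F4.
- Aryllithium 22 adds to F4 at −78 °C (fast 1,2-addition, little enolisation) to give the secondary carbinol F5 as a mixture of carbinol epimers.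
- A second Dess–Martin oxidation converges both epimers and comes back to the route at 24.

**Step 5, CBS reduction.** The carbinol centre set here is relayed to C1 and C2 in step 6, so incomplete facial control (the small substituent is a β-branched CH2 group) would directly lower the yield of the correct lactone. The fallback sets out from enone 11 and replaces catalyst control by separation and inversion.
- NaBH4 with CeCl3·7H2O (MeOH, −78 °C) gives 12 together with its C5 epimer, the (3R,5S)-hydroxy ester F6.
- PPTS lactonisation gives 13 and the trans-lactone F7, which are separated on silica.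
- F7 is opened with LiOH (THF/H2O, then mild acidification) to the (3R,5S)-hydroxy acid F8.
- Mitsunobu lactonisation of F8 (PPh3, DIAD, toluene, high dilution) closes the ring with inversion at the carbinol carbon and comes back to the route at 13.

## Further compounds

F1 | step 6 | (2R,4R)-2-[(2E)-6-methylhepta-2,5-dien-2-yl]-4-phenyl-3,4-dihydro-2H-pyran-6-yl diphenyl phosphate | O=P(Oc1ccccc1)(Oc1ccccc1)OC1=C[C@H](c2ccccc2)C[C@H](/C(C)=C/CC=C(C)C)O1
F2 | step 6 | (2R,4R)-6-[2,6-bis(methoxymethoxy)-3,4-dimethoxyphenyl]-2-[(2E)-6-methylhepta-2,5-dien-2-yl]-4-phenyl-3,4-dihydro-2H-pyran | COCOc1cc(OC)c(OC)c(OCOC)c1C1=C[C@H](c2ccccc2)C[C@H](/C(C)=C/CC=C(C)C)O1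
F3 | step 9 | [(1R,2S,6R)-3-methyl-2-(3-methylbut-2-en-1-yl)-6-phenylcyclohex-3-en-1-yl]methanol | OC[C@@H]1[C@H](CC=C(C)C)C(C)=CC[C@H]1c1ccccc1
F4 | step 9 | (1R,2S,6R)-3-methyl-2-(3-methylbut-2-en-1-yl)-6-phenylcyclohex-3-ene-1-carbaldehyde | O=C[C@@H]1[C@H](CC=C(C)C)C(C)=CC[C@H]1c1ccccc1
F5 | step 9 | [2,6-bis(methoxymethoxy)-3,4-dimethoxyphenyl][(1R,2S,6R)-3-methyl-2-(3-methylbut-2-en-1-yl)-6-phenylcyclohex-3-en-1-yl]methanol (both carbinol epimers) | COCOc1cc(OC)c(OC)c(OCOC)c1C(O)[C@@H]1[C@H](CC=C(C)C)C(C)=CC[C@H]1c1ccccc1
F6 | step 5 | methyl (3R,5S,6E)-5-hydroxy-6,10-dimethyl-3-phenylundeca-6,9-dienoate | COC(=O)C[C@H](c1ccccc1)C[C@H](O)/C(C)=C/CC=C(C)C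
F7 | step 5 | (4R,6S)-6-[(2E)-6-methylhepta-2,5-dien-2-yl]-4-phenyltetrahydro-2H-pyran-2-one (trans) | O=C1C[C@H](c2ccccc2)C[C@@H](/C(C)=C/CC=C(C)C)O1
F8 | step 5 | (3R,5S,6E)-5-hydroxy-6,10-dimethyl-3-phenylundeca-6,9-dienoic acid | OC(=O)C[C@H](c1ccccc1)C[C@H](O)/C(C)=C/CC=C(C)C
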